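**Plan**
1. Cuts, in order: C3–Br (late SEAr), N1–H (masked as N–Ts), the C2=C3 unsaturation (back to the indoline level), then C5–Br and C6–Br (back to C5–SiMe3 and C6–SiMe3).
2. Enabling feature: in the benzo ring C3a–C4–C5–C6–C7–C7a, C4 and C7 bear only H and C5 and C6 bear identical groups. C3a and C7a are bridged by C3–C2–N1 of the five-membered ring, so the six carbons are three alkynes, two of them tethered.
3. Core cut: C3a–C7a, C4–C5 and C6–C7. This gives an N-ethynyl-N-(but-3-ynyl)sulfonamide (C7≡C7a on N1, C3a≡C4 on C3) and bis(trimethylsilyl)acetylene (C5≡C6).
4. The diyne is cut at N1–C7a (alkynyliodonium N-alkynylation) and at N–S (sulfonylation of but-3-yn-1-amine).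
5. Forward: the chain is assembled on nitrogen (steps 1–3) and both rings close together in step 4. Si→Br exchange at C5/C6, dehydrogenation, N–S cleavage and C3 bromination follow.
6. Stereochemistry: the target is planar and achiral and no isolated compound on the way has a stereocentre, so none has to be set.

Key step: step 4

Assumption: the target SMILES contains no stereogenic element, so it describes one achiral compound and the question of a single enantiomer does not arise.

**Step 1**
Reactants: 1 but-3-yn-1-amine; 2 p-toluenesulfonyl chloride
Product: 3 N-(but-3-yn-1-yl)-4-methylbenzenesulfonamide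
Conditions: Et3N (1.5 equiv), CH2Cl2, 0 °C → rt
Reagents that add atoms: none
Why: Hinsberg-type N-sulfonylation of a primary amine; the alkyne is inert and the sulfonamide formed is far less nucleophilic than 1, so the reaction should stop after one sulfonyl transfer.

**Step 2**
Reactants: 3 N-(but-3-yn-1-yl)-4-methylbenzenesulfonamide; 4 phenyl[(trimethylsilyl)ethynyl]iodonium triflate
Product: 6 N-(but-3-yn-1-yl)-4-methyl-N-[(trimethylsilyl)ethynyl]benzenesulfonamide, via potassium sulfonamidate 5 (not isolated)
Conditions: KHMDS (1.0 equiv), toluene, 0 °C; then 4 (1.2 equiv), 0 °C → rt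
Reagents that add atoms: none
Why: N-alkynylation of a sulfonamide anion with an alkynyl(aryl)iodonium salt (conjugate addition at the β-carbon, loss of PhI, 1,2-silyl shift of the alkylidene carbene); one equivalent of base removes only the much more acidic N–H, so the terminal alkyne stays untouched and no copper is present that could couple it.

**Step 3**
Reactants: 6 N-(but-3-yn-1-yl)-4-methyl-N-[(trimethylsilyl)ethynyl]benzenesulfonamide
Product: 7 N-(but-3-yn-1-yl)-N-ethynyl-4-methylbenzenesulfonamide
Conditions: K2CO3 (0.2 equiv), MeOH/THF, 0 °C
Reagents that add atoms: none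
Why: Base-catalysed methanolysis of the alkynyl C–Si bond (protodesilylation); the sulfonyl group tempers the ynamide enough for it to tolerate cold carbonate/methanol.

**Step 4**
Reactants: 7 N-(but-3-yn-1-yl)-N-ethynyl-4-methylbenzenesulfonamide; 8 bis(trimethylsilyl)acetylene
Product: 10 1-tosyl-5,6-bis(trimethylsilyl)indoline, via cobaltacyclopentadiene 9 (not isolated)
Conditions: CpCo(CO)2 (10 mol %), 8 (20 equiv)/toluene, reflux, hν (visible lamp), 7 added by syringe pump over 10 h; excess 8 recovered by distillation
Reagents that add atoms: none
Why: Heat and light strip CO from CpCo(CO)2, and the CpCo fragment binds both alkynes of 7 and couples them oxidatively to cobaltacyclopentadiene 9, which makes C3a–C7a. This closes the ring N1–C2–C3–C3a–C7a by intramolecular cyclometallation in a 5-exo,exo sense, with both terminal CH carbons (future C4 and C7) left outside the ring on cobalt; the three-atom tether allows no other ring size. Alkyne 8 then coordinates to 9, is taken up across the two Co–C bonds, and reductive elimination forms C4–C5 and C6–C7, so the six-membered ring closes intermolecularly as an arene and CpCo is returned. The closest known reaction type is the CpCo-catalysed [2+2+2] cocyclisation of α,ω-diynes with bis(trimethylsilyl)acetylene, and ynamide-tethered diynes are established substrates in Rh- and Co-catalysed versions that lead to indolines. The selectivity required is cross-cyclisation over oligomerisation of 7: for steric reasons 8 does not trimerise with itself and can serve as co-solvent, while slow addition keeps the stationary concentration of 7 low. Regiochemistry cannot arise because 8 is symmetric, and no stereocentre is formed.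

**Step 5**
Reactants: 10 1-tosyl-5,6-bis(trimethylsilyl)indoline
Product: 12 5,6-dibromo-1-tosylindoline, via 5-bromo-1-tosyl-6-(trimethylsilyl)indoline 11 (not isolated)
Conditions: Br2 (2.3 equiv), pyridine (1 equiv), CH2Cl2, 0 °C → rt, dark; aq. Na2S2O3
Reagents that add atoms: bromine, BrBr
Why: Double electrophilic ipso-bromodesilylation through β-silicon-stabilised arenium ions; C5 is para to N1 and C6 para to the C3a alkyl branch, strain relief between the neighbouring silyl groups speeds the first exchange, the C4–H and C7–H sites cannot compete with C–Si, and pyridine traps traces of HBr that would cause protodesilylation.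

**Step 6**
Reactants: 12 5,6-dibromo-1-tosylindoline
Product: 13 5,6-dibromo-1-tosyl-1H-indole
Conditions: DDQ (2.5 equiv), PhCl, 120 °C
Reagents that add atoms: none
Why: Quinone dehydrogenation of an N-sulfonylindoline (hydride abstraction, then proton loss) driven by aromatisation of the pyrrole ring; aryl bromides, the sulfonamide and the electron-poor tosyl methyl group are inert to DDQ, and heat compensates for the deactivated ring.

**Step 7**
Reactants: 13 5,6-dibromo-1-tosyl-1H-indole
Product: 14 5,6-dibromo-1H-indole
Conditions: KOH (5 equiv), THF/MeOH/H2O, 60 °C; then 1 M HCl to pH 7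
Reagents that add atoms: none
Why: Nucleophilic S–N cleavage of an N-sulfonylindole by hydroxide; the indolide, stabilised further by two bromines, is a good leaving group, so non-reductive conditions suffice and the C–Br bonds are kept.

**Step 8**
Reactants: 14 5,6-dibromo-1H-indole
Product: 15 3,5,6-tribromo-1H-indole
Conditions: NBS (1.0 equiv), DMF, 0 °C, dark
Reagents that add atoms: N-bromosuccinimide, O=C1CCC(=O)N1Br
Why: Electrophilic aromatic substitution at C3, the enamine-like and most nucleophilic position of a 1H-indole; the benzo ring is deactivated by its two bromines and C2 reacts only after C3, so one equivalent of NBS in the cold should stop at the tribromide.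

**Compound list**
1 | but-3-yn-1-amine | C#CCCN | starting material
2 | p-toluenesulfonyl chloride | Cc1ccc(cc1)S(Cl)(=O)=O | starting material
3 | N-(but-3-yn-1-yl)-4-methylbenzenesulfonamide | C#CCCNS(=O)(=O)c1ccc(C)cc1 | intermediate
4 | phenyl[(trimethylsilyl)ethynyl]iodonium triflate | C[Si](C)(C)C#C[I+]c1ccccc1.[O-]S(=O)(=O)C(F)(F)F | starting material
5 | potassium N-(but-3-yn-1-yl)-4-methylbenzenesulfonamidate (not isolated) | C#CCC[N-]S(=O)(=O)c1ccc(C)cc1.[K+] | intermediate
6 | N-(but-3-yn-1-yl)-4-methyl-N-[(trimethylsilyl)ethynyl]benzenesulfonamide | C#CCCN(C#C[Si](C)(C)C)S(=O)(=O)c1ccc(C)cc1 | intermediate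
7 | N-(but-3-yn-1-yl)-N-ethynyl-4-methylbenzenesulfonamide | C#CCCN(C#C)S(=O)(=O)c1ccc(C)cc1 | intermediate
8 | bis(trimethylsilyl)acetylene | C[Si](C)(C)C#C[Si](C)(C)C | starting material
9 | (cyclopentadienyl)cobaltacyclopentadiene fused to the N-tosylpyrrolidine ring, Co bound to the future C4 and C7 (not isolated; Cp written as its anion) | [cH-]1cccc1.[Co+]2C=C3CCN(S(=O)(=O)c4ccc(C)cc4)C3=C2 | intermediate
10 | 1-tosyl-5,6-bis(trimethylsilyl)indoline | C[Si](C)(C)c1cc2CCN(S(=O)(=O)c3ccc(C)cc3)c2cc1[Si](C)(C)C | intermediate
11 | 5-bromo-1-tosyl-6-(trimethylsilyl)indoline (not isolated) | Brc1cc2CCN(S(=O)(=O)c3ccc(C)cc3)c2cc1[Si](C)(C)C | intermediate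
12 | 5,6-dibromo-1-tosylindoline | Brc1cc2CCN(S(=O)(=O)c3ccc(C)cc3)c2cc1Br | intermediate
13 | 5,6-dibromo-1-tosyl-1H-indole | Brc1cc2ccn(S(=O)(=O)c3ccc(C)cc3)c2cc1Br | intermediate
14 | 5,6-dibromo-1H-indole | Brc1cc2cc[nH]c2cc1Br | intermediate
15 | 3,5,6-tribromo-1H-indole | Brc1cc2[nH]cc(Br)c2cc1Br | target

Total step count: 8. Longest linear sequence: 8 steps (1 → 15).

**Steps most likely to fail**

Step 4. Self-oligomerisation of the diyne, or thermal and hydrolytic loss of the terminal ynamide, may outrun capture of the metallacycle by the very hindered disilyl alkyne. The fallback changes the C5/C6 two-carbon unit and its ipso handle from silicon to boron. It sets out from 7. Diyne 7 is cocyclised under Co2(CO)8 mediation in hot xylene with bis(pinacolatoboryl)acetylene, which is flatter at the alkyne carbons and more electrophilic. The same three bonds and two rings form, giving 1-tosyl-5,6-bis(4,4,5,5-tetramethyl-1,3,2-dioxaborolan-2-yl)indoline F1. Copper(II)-mediated bromodeboronation (CuBr2, MeOH/H2O, 80 °C) then exchanges both boryl groups for bromine. The route is rejoined at 12.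

Step 6. Hydride abstraction may stall because the N-sulfonyl group and two bromines deactivate the indoline, and forcing conditions may lead to decomposition. The fallback inverts the order of deprotection and oxidation. It sets out from 12. The sulfonamide is hydrolysed in concentrated H2SO4 with aqueous work-up to give 5,6-dibromoindoline F2. As a free secondary aniline, F2 should be dehydrogenated readily by activated MnO2 in CH2Cl2 at rt. The route is rejoined at 14, bypassing 13.

Step 5. The second silicon-to-bromine exchange may stop at the monobromide stage next to the new bromine, or adventitious acid may cause protodesilylation. The fallback uses a stronger electrophile followed by halogen exchange. It sets out from 10. ICl (2.5 equiv, CH2Cl2, 0 °C) should replace both silyl groups to give 5,6-diiodo-1-tosylindoline F3. Copper(I)-mediated aromatic halogen exchange with excess CuBr in DMF at 140 °C, driven by formation of CuI, then converts both C–I bonds into C–Br bonds. The route is rejoined at 12.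

**Further compounds**
F1 | step 4 | 1-tosyl-5,6-bis(4,4,5,5-tetramethyl-1,3,2-dioxaborolan-2-yl)indoline | CC1(C)OB(OC1(C)C)c1cc2CCN(S(=O)(=O)c3ccc(C)cc3)c2cc1B1OC(C)(C)C(C)(C)O1
F2 | step 6 | 5,6-dibromoindoline | Brc1cc2CCNc2cc1Br
F3 | step 5 | 5,6-diiodo-1-tosylindoline | Ic1cc2CCN(S(=O)(=O)c3ccc(C)cc3)c2cc1I
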